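## Structural features

The target is a 2,3-dihydro-4H-chromen-4-one: benzene ring A is fused to the oxygen heterocycle ring C, and a 4-hydroxyphenyl ring B is attached at C2. Ring A carries three contiguous oxygens, free hydroxyls at C5 and C7 and a methyl ether at C6 between them, with C8 unsubstituted. C2 (R, aryl) and C3 (R, acetoxy) are adjacent stereocentres in a trans, diequatorial relationship. Several features are fragile: C3–H is α to the ketone and can epimerise, base opens ring C by β-elimination of the O1 phenoxide (which racemises C2), the C3 acetate is an activated secondary ester that hydrolyses and migrates easily, and the C2–O1 bond is benzylic. The real difficulty is to set two adjacent, enolisable stereocentres and to acylate only the C3 oxygen among four hydroxyl groups, with an end-game that stays close to neutral. A second problem is the regiochemistry of ring A: the acyl carbon C4 and the ether oxygen O1 must sit on the C8 side of a 5,6,7-trioxygenated ring. The key step exploits C3, which bears an oxygen and lies between the C4 carbonyl and the C2 carbinol carbon, so a carbene centred on C3 can acquire the C3–O bond and the C2–C3 bond in one operation.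

## Logic of the disconnections

20 to 19: the three phenolic O–H groups are traced back to three O–CH2Ph bonds. The last step must be neutral because of the acetate and the base-labile ring C. The gain is that all three phenols are masked alike and released together. The demand is a hydrogenolysis that stops before the benzylic C2–O1 bond or the ketone is touched.

19 to 18 to 17: the acetyl C–O bond is cut, then the O–CH2 bond of a 4-methoxybenzyl ether on the C3 oxygen. The C3 oxygen is the only non-phenolic one and needs a group that can be removed while three benzyl ethers stay. The gain is that C3–OH is the only free hydroxyl when it is acylated. The demand is an oxidative ether cleavage selective for the methoxy-substituted benzyl group and an acylation that does not epimerise C3.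

17 to 16: the O1–C2 bond is cut. This opens ring C to an acyclic aldol with no ring and two stereocentres in a 1,2-relationship. Because the forward bond formation is an SN2 displacement with inversion, the carbinol carbon of 16 must be S, which makes 16 the syn isomer. The demand is that substitution outruns β-elimination and ionisation at the benzylic carbon.

16 to 15: an O–Si bond is added on the ring A phenol. This oxygen has to be capped while a carbene is generated next to it. The demand is a desilylation that does not trigger retro-aldol cleavage.

15 to 11 + 12 + 13 (through 14): the C3–O bond and the C2–C3 bond (flavonoid numbering) are cut, both at the former diazo carbon. The gain is the largest of the route: three achiral pieces, two of them purchased, and both stereocentres arise here. The demand is that the enol is trapped by the aldehyde faster than it tautomerises, with syn and facial selectivity supplied by the chiral acid.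

11 to 9 (through 10) to 8: the C=N2 unit is traced to the methyl group of an aryl methyl ketone, and the silyl ether to the free phenol. The gain is a simple ortho-hydroxy acetophenone. The demand is activation of the weakly acidic methyl ketone for diazo transfer without disturbing the aryl silyl ether.

8 to 6 (through 7): the aryl–acyl bond C4a–C4 is cut. 6 has a mirror plane, so its two free ring positions are equivalent and acylation can only give the required pattern. The demand is C-acylation under conditions that spare two benzyl ethers.

6 to 4 (through 5): the aryl C–O bond is traced to an aryl–CHO bond. This connects the symmetrical phenol to a gallate-type benzoate in which the central oxygen is already methylated. The demand is aryl rather than hydride migration in the peracid adduct.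

4 to 3 to 2 to 1: two oxidation-level adjustments and a double O-benzylation lead back to commercial 1.

## Other disconnections considered

Alternative 1: The cut is the C3–C4 bond. The precursor would be the dialdehyde 2-[3,5-bis(benzyloxy)-2-formyl-4-methoxyphenoxy]-2-[4-(benzyloxy)phenyl]acetaldehyde A1, in which O1–C2 already exists and C2 is an epimerisable α-aryl-α-aryloxy aldehyde centre. A chiral triazolium-derived carbene would add to the ring A formyl group, the acyl anion equivalent would attack the side-chain aldehyde, and ring C would close to (2R,3R)-5,7,4'-tri-O-benzyl-6-methoxyaromadendrin A2, which is the same compound as 18. The two enantiomers of A1 interconvert through the enol, so one of them would be funnelled to product.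
- In its favour: ring C and both stereocentres come from one catalytic step. No group is needed on the C3 oxygen or on the ring A phenol. Only acetylation and hydrogenolysis remain, three steps fewer after the key step than in the chosen plan. On protecting-group economy and on step economy after the key step it is the better plan.
- Against it here: the carbene must pick the hindered, electron-rich, doubly ortho-substituted aryl aldehyde as acyl donor over the more electrophilic aliphatic one; the reverse choice gives the isomeric 4-hydroxychroman-3-one. A1 is liable to self-condensation and would need about five steps from 6, with the two aldehydes unmasked at different times. Intramolecular benzoin closures are well grounded for aldehyde–ketone pairs, but an aldehyde–aldehyde closure with dynamic resolution of an α-aryloxy centre has thin support.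
- Comparison: structurally the two plans are equal, since both treat C3 as the linchpin. Mechanistically, Alternative 1 exchanges one chemoselectivity question (trapping against proton shift) for another (which aldehyde becomes the acyl anion), and it runs under basic conditions, which is worse for an enolisable α-ketol. The total count should be similar or slightly lower.

Alternative 2: The cut runs through O1–C2 and C3–C4. A chiral phosphoric acid would dehydrate 3,5-bis(benzyloxy)-2-(hydroxymethyl)-4-methoxyphenol A3 to the ortho-quinone methide 3,5-bis(benzyloxy)-4-methoxy-6-methylidenecyclohexa-2,4-dien-1-one A4. A4 would undergo [4+2] cycloaddition with (E)-2-[4-(benzyloxy)phenyl]ethenyl acetate A5 to give the trans flavan (2R,3S)-5,7-bis(benzyloxy)-2-[4-(benzyloxy)phenyl]-6-methoxychroman-3-yl acetate A6. The C3 descriptor of A6 differs from that of the target only because C4 is still a methylene group. Oxidation of C4 would then give 19, and step 13 would finish.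
- In its favour: it is convergent, ring C and both stereocentres form together, and the E geometry maps onto the trans relationship. The acetate arrives with the two-carbon partner, so no temporary group on the C3 oxygen and no separate acetylation are needed. On this point and on nominal step count (about ten) it is the better plan.
- Against it here: C4 is at the wrong oxidation level. A benzylic methylene must be oxidised late in the presence of C2–H (also benzylic and ether-activated) and three benzyl ethers, probably in two operations. The enol acetate is a weak 2π partner whose polarisation by the acetoxy group opposes that by the 4-alkoxyaryl group, so the regiochemistry is not assured. A4 has an unsubstituted methide carbon, a class for which asymmetric induction by a phosphate is less secure. A5 must be geometrically pure.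
- Comparison: the plans are equal in convergence. Alternative 2 is better in direct ring formation and in handling the acetate. It is worse in oxidation-state economy and in the risk of its last oxidation, which falls on the most valuable intermediate.

Alternative 3: The cut runs through O1–C8a and C4–C4a. Fluoride would release the aryne 3,5-bis(benzyloxy)-1,2-didehydro-4-methoxybenzene A8 from 3,5-bis(benzyloxy)-4-methoxy-2-(trimethylsilyl)phenyl trifluoromethanesulfonate A7. The alkoxide of the anti ester methyl (2R,3R)-3-[4-(benzyloxy)phenyl]-3-hydroxy-2-[(4-methoxybenzyl)oxy]propanoate A9 would add to C8a, and the C4a aryl anion would attack the ester carbonyl to close ring C. The product would be (2R,3R)-5,7,4'-tri-O-benzyl-3-O-(4-methoxybenzyl)-6-methoxyaromadendrin A10, identical with 17.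
- In its favour: the benzyloxy group next to the aryne should steer the oxygen nucleophile to the remote carbon, which is the required regiochemistry. Ring C closes in the key step without any inversion. Desilylation and the Mitsunobu closure are avoided, two steps fewer after the key step, and on these points it is the better plan. The end-game from A10 is the same as steps 11 to 13.
- Against it here: both stereocentres must be made beforehand in a separate, auxiliary-based anti glycolate aldol of several steps. The alkoxide of an aldol adduct under basic fluoride conditions invites retro-aldol cleavage and epimerisation α to the ester. A secondary alkoxide is a modest aryne partner, and protonation of the aryl anion (plain O-arylation) competes with acyl capture. A7 needs about three steps from 6.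
- Comparison: the plans are equal in regiochemical logic, since both rely on the symmetrical phenol 6. Alternative 3 is mechanistically more threatening to the stereocentres, because its key step is anionic where the chosen one is acid-mediated. In step economy it is shorter after the key step and longer before it, so the totals should be similar, and it sets no stereocentre catalytically.

Key step: step 8

Assumption: the sense of induction of the BINOL-derived phosphoric acid cannot be assigned in advance for this enol and aldehyde pair, so the enantiomer used is the one leading to the (2R,3S) adduct.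

## Route

Step 1
Reactants: 1 methyl 3,5-dihydroxy-4-methoxybenzoate
Product: 2 methyl 3,5-bis(benzyloxy)-4-methoxybenzoate
Conditions: BnBr, K2CO3, DMF, 60 °C
Reagents that add atoms: benzyl bromide, BrCc1ccccc1
Why: Williamson ether synthesis on the two equivalent phenols; the methyl ester and the methyl ether are inert to K2CO3 in DMF.

Step 2
Reactants: 2 methyl 3,5-bis(benzyloxy)-4-methoxybenzoate
Product: 3 [3,5-bis(benzyloxy)-4-methoxyphenyl]methanol
Conditions: LiAlH4, THF, 0 °C
Reagents that add atoms: none
Why: Hydride reduction of the aryl ester to the benzylic alcohol; aryl benzyl ethers are inert to LiAlH4.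

Step 3
Reactants: 3 [3,5-bis(benzyloxy)-4-methoxyphenyl]methanol
Product: 4 3,5-bis(benzyloxy)-4-methoxybenzaldehyde
Conditions: MnO2, CH2Cl2, rt
Reagents that add atoms: none
Why: Activated MnO2 oxidises benzylic alcohols selectively and stops at the aldehyde.

Step 4
Reactants: 4 3,5-bis(benzyloxy)-4-methoxybenzaldehyde
Product: 6 3,5-bis(benzyloxy)-4-methoxyphenol, via formate ester 5 (not isolated)
Conditions: mCPBA, CH2Cl2, 0 °C to rt; aq. NaHCO3 wash; then K2CO3 (cat.), MeOH, rt
Reagents that add atoms: 3-chloroperoxybenzoic acid, OOC(=O)c1cccc(Cl)c1
Why: Dakin-type Baeyer–Villiger oxidation: in the peracid adduct the electron-rich trioxygenated aryl group should migrate in preference to hydride, and the resulting aryl formate is methanolysed to the phenol.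

Step 5
Reactants: 6 3,5-bis(benzyloxy)-4-methoxyphenol
Product: 8 1-[4,6-bis(benzyloxy)-2-hydroxy-5-methoxyphenyl]ethanone, via ketiminium chloride 7 (not isolated)
Conditions: MeCN, ZnCl2 (0.2 equiv), HCl (g), Et2O, 0 °C; then H2O, 80 °C
Reagents that add atoms: acetonitrile, CC#N; water, O (hydrogen chloride, Cl, enters intermediate 7 only)
Why: Houben–Hoesch acylation of a phloroglucinol-type phenol: the two free ring positions of 6 are equivalent by symmetry and each is ortho to the hydroxyl and ortho/para to the benzyloxy groups, so the nitrilium electrophile can give only this ketimine. Hydrolysis releases the chelated ortho-hydroxy ketone, and no hard Lewis acid capable of O-debenzylation is used at elevated temperature.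

Step 6
Reactants: 8 1-[4,6-bis(benzyloxy)-2-hydroxy-5-methoxyphenyl]ethanone
Product: 9 1-[4,6-bis(benzyloxy)-2-(tert-butyldimethylsilyloxy)-5-methoxyphenyl]ethanone
Conditions: TBSCl, imidazole, 4-(dimethylamino)pyridine (cat.), DMF, rt
Reagents that add atoms: tert-butyldimethylsilyl chloride, CC(C)(C)[Si](C)(C)Cl
Why: Imidazole-promoted O-silylation of the chelated phenol; capping this oxygen later prevents intramolecular O–H insertion of the carbene, and the aryl silyl ether can be removed by fluoride without touching benzyl or 4-methoxybenzyl ethers.

Step 7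
Reactants: 9 1-[4,6-bis(benzyloxy)-2-(tert-butyldimethylsilyloxy)-5-methoxyphenyl]ethanone
Product: 11 1-[4,6-bis(benzyloxy)-2-(tert-butyldimethylsilyloxy)-5-methoxyphenyl]-2-diazoethanone, via trifluoroacetyl diketone 10 (not isolated)
Conditions: LiN(SiMe3)2, THF, −78 °C; CF3CO2CH2CF3; aq. NH4Cl; then 4-acetamidobenzenesulfonyl azide, Et3N, H2O, MeCN, rt
Reagents that add atoms: 4-acetamidobenzenesulfonyl azide, CC(=O)Nc1ccc(cc1)S(=O)(=O)N=[N+]=[N-]; 2,2,2-trifluoroethyl trifluoroacetate, O=C(OCC(F)(F)F)C(F)(F)F (its trifluoroacetyl group is carried by intermediate 10 only)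
Why: Deacylative (detrifluoroacetylative) diazo transfer: the kinetic lithium enolate of the methyl ketone is C-acylated to the trifluoromethyl β-diketone 10, which is acidic enough for Regitz-type diazo transfer, and the trifluoroacetyl group then leaves as the N-acylsulfonamide. The methyl group is the only enolisable position, and C-acylation of lithium enolates of ortho-silyloxy acetophenones is established practice.

Step 8
Reactants: 11 1-[4,6-bis(benzyloxy)-2-(tert-butyldimethylsilyloxy)-5-methoxyphenyl]-2-diazoethanone; 12 4-methoxybenzyl alcohol; 13 4-(benzyloxy)benzaldehyde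
Product: 15 (2R,3S)-1-[4,6-bis(benzyloxy)-2-(tert-butyldimethylsilyloxy)-5-methoxyphenyl]-3-[4-(benzyloxy)phenyl]-3-hydroxy-2-[(4-methoxybenzyl)oxy]propan-1-one, via PMB-oxy enol 14 (not isolated)
Conditions: Rh2(OAc)4 (2 mol %), 3,3'-bis(2,4,6-triisopropylphenyl)-1,1'-binaphthyl-2,2'-diyl hydrogen phosphate (10 mol %, enantiomer giving 15), 4 Å MS, CH2Cl2, 0 °C, slow addition of 11 to 12 and 13 (both in excess)
Reagents that add atoms: none
Why: Rh2(OAc)4 extrudes dinitrogen from 11 to give an electrophilic rhodium carbene, the oxygen of 12 adds to it, and the oxonium ylide relaxes to the enol 14 (a delayed 1,2-proton shift). The phosphoric acid accepts a hydrogen bond from the enol hydroxyl at its P=O oxygen and activates the carbonyl of 13 with its acidic O–H, so C–C bond formation in this closed assembly should be faster than tautomerisation of 14 to the plain O–H insertion ketone. The closest known reaction type is the Rh2(OAc)4 and chiral phosphoric acid co-catalysed three-component coupling of diazo carbonyl compounds, alcohols and aldehydes or imines through trapping of oxonium ylides, here applied to an aryl diazomethyl ketone. No ring is closed. The two new stereocentres, C2 and C3 of the propanone, arise together in the C–C bond-forming event: the syn relationship should follow from the (Z)-enol held in the hydrogen-bonded transition state, and the absolute sense from the 3,3'-aryl pocket of the acid, which exposes one face of the aldehyde. Capture of the carbene by the external O–H rather than by the two ortho oxygens is needed; it is favoured because the doubly ortho-substituted aryl ketone is twisted out of the ring plane, the phenol is capped by a bulky silyl group, and 12 is in excess while 11 is added slowly. Aldehyde 13 cannot enolise, and the acid-only, low-temperature medium protects the enolisable, retro-aldol-prone adduct.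

Step 9
Reactants: 15 (2R,3S)-1-[4,6-bis(benzyloxy)-2-(tert-butyldimethylsilyloxy)-5-methoxyphenyl]-3-[4-(benzyloxy)phenyl]-3-hydroxy-2-[(4-methoxybenzyl)oxy]propan-1-one
Product: 16 (2R,3S)-1-[4,6-bis(benzyloxy)-2-hydroxy-5-methoxyphenyl]-3-[4-(benzyloxy)phenyl]-3-hydroxy-2-[(4-methoxybenzyl)oxy]propan-1-one
Conditions: Bu4NF, AcOH, THF, 0 °C
Reagents that add atoms: none
Why: Fluoride cleaves the aryl silyl ether, which is far more labile than an alkyl one because phenoxide is the better leaving group. Acetic acid buffers the medium so that the β-hydroxy ketone should neither epimerise at C2 nor undergo retro-aldol cleavage.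

Step 10
Reactants: 16 (2R,3S)-1-[4,6-bis(benzyloxy)-2-hydroxy-5-methoxyphenyl]-3-[4-(benzyloxy)phenyl]-3-hydroxy-2-[(4-methoxybenzyl)oxy]propan-1-one
Product: 17 (2R,3R)-5,7-bis(benzyloxy)-2-[4-(benzyloxy)phenyl]-6-methoxy-3-[(4-methoxybenzyl)oxy]-2,3-dihydro-4H-chromen-4-one
Conditions: PPh3, DIAD, THF, 0 °C to rt
Reagents that add atoms: none
Why: Intramolecular Mitsunobu etherification: the chelated phenol is acidic enough to protonate the betaine, the only alcohol is activated as its alkoxyphosphonium ion, and the phenoxide displaces it in a 6-exo-tet SN2 reaction with inversion. This turns the (S)-carbinol into C2 (R) and gives the 2,3-trans ring; C3 is not involved and keeps its configuration.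

Step 11
Reactants: 17 (2R,3R)-5,7-bis(benzyloxy)-2-[4-(benzyloxy)phenyl]-6-methoxy-3-[(4-methoxybenzyl)oxy]-2,3-dihydro-4H-chromen-4-one
Product: 18 (2R,3R)-5,7-bis(benzyloxy)-2-[4-(benzyloxy)phenyl]-3-hydroxy-6-methoxy-2,3-dihydro-4H-chromen-4-one
Conditions: DDQ, CH2Cl2/aq. pH 7 buffer, 0 °C to rt
Reagents that add atoms: none
Why: Oxidative cleavage of the 4-methoxybenzyl ether by DDQ (hydride abstraction to the stabilised oxocarbenium ion, then hydrolysis). Plain aryl benzyl ethers are much harder to oxidise, and C2–H, although benzylic, is deactivated by the adjacent carbonyl-bearing carbon and by O1 being part of a vinylogous ester.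

Step 12
Reactants: 18 (2R,3R)-5,7-bis(benzyloxy)-2-[4-(benzyloxy)phenyl]-3-hydroxy-6-methoxy-2,3-dihydro-4H-chromen-4-one
Product: 19 (2R,3R)-5,7-bis(benzyloxy)-2-[4-(benzyloxy)phenyl]-6-methoxy-4-oxo-3,4-dihydro-2H-chromen-3-yl acetate
Conditions: Ac2O, pyridine, 4-(dimethylamino)pyridine (cat.), CH2Cl2, 0 °C
Reagents that add atoms: acetic anhydride, CC(=O)OC(C)=O
Why: Nucleophilic catalysis of O-acylation; the C3 hydroxyl is the only free OH, so no selectivity problem arises, and the mild base at low temperature should not epimerise C3 or open ring C.

Step 13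
Reactants: 19 (2R,3R)-5,7-bis(benzyloxy)-2-[4-(benzyloxy)phenyl]-6-methoxy-4-oxo-3,4-dihydro-2H-chromen-3-yl acetate
Product: 20 (2R,3R)-5,7-dihydroxy-2-(4-hydroxyphenyl)-6-methoxy-4-oxo-3,4-dihydro-2H-chromen-3-yl acetate (6-methoxyaromadendrin 3-O-acetate)
Conditions: H2 (1 atm), 10% Pd/C, EtOAc, rt
Reagents that add atoms: none
Why: Hydrogenolysis of the three aryl benzyl ethers on palladium under neutral conditions, which spares the acetate and both stereocentres. The aryl ketone is a chelated vinylogous ester and is reduced much more slowly, so the reaction is stopped after uptake of three equivalents of hydrogen.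

## Compound list

1 | methyl 3,5-dihydroxy-4-methoxybenzoate | COC(=O)c1cc(O)c(OC)c(O)c1 | starting material
2 | methyl 3,5-bis(benzyloxy)-4-methoxybenzoate | COC(=O)c1cc(OCc2ccccc2)c(OC)c(OCc2ccccc2)c1 | intermediate
3 | [3,5-bis(benzyloxy)-4-methoxyphenyl]methanol | OCc1cc(OCc2ccccc2)c(OC)c(OCc2ccccc2)c1 | intermediate
4 | 3,5-bis(benzyloxy)-4-methoxybenzaldehyde | O=Cc1cc(OCc2ccccc2)c(OC)c(OCc2ccccc2)c1 | intermediate
5 | 3,5-bis(benzyloxy)-4-methoxyphenyl formate | O=COc1cc(OCc2ccccc2)c(OC)c(OCc2ccccc2)c1 | intermediate (not isolated)
6 | 3,5-bis(benzyloxy)-4-methoxyphenol | Oc1cc(OCc2ccccc2)c(OC)c(OCc2ccccc2)c1 | intermediate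
7 | 1-[4,6-bis(benzyloxy)-2-hydroxy-5-methoxyphenyl]ethan-1-iminium chloride | CC(=[NH2+])c1c(O)cc(OCc2ccccc2)c(OC)c1OCc1ccccc1.[Cl-] | intermediate (not isolated)
8 | 1-[4,6-bis(benzyloxy)-2-hydroxy-5-methoxyphenyl]ethanone | CC(=O)c1c(O)cc(OCc2ccccc2)c(OC)c1OCc1ccccc1 | intermediate
9 | 1-[4,6-bis(benzyloxy)-2-(tert-butyldimethylsilyloxy)-5-methoxyphenyl]ethanone | CC(=O)c1c(O[Si](C)(C)C(C)(C)C)cc(OCc2ccccc2)c(OC)c1OCc1ccccc1 | intermediate
10 | 1-[4,6-bis(benzyloxy)-2-(tert-butyldimethylsilyloxy)-5-methoxyphenyl]-4,4,4-trifluorobutane-1,3-dione | O=C(CC(=O)C(F)(F)F)c1c(O[Si](C)(C)C(C)(C)C)cc(OCc2ccccc2)c(OC)c1OCc1ccccc1 | intermediate (not isolated)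
11 | 1-[4,6-bis(benzyloxy)-2-(tert-butyldimethylsilyloxy)-5-methoxyphenyl]-2-diazoethanone | COc1c(OCc2ccccc2)cc(O[Si](C)(C)C(C)(C)C)c(c1OCc1ccccc1)C(=O)C=[N+]=[N-] | intermediate
12 | 4-methoxybenzyl alcohol | COc1ccc(CO)cc1 | starting material
13 | 4-(benzyloxy)benzaldehyde | O=Cc1ccc(OCc2ccccc2)cc1 | starting material
14 | (Z)-1-[4,6-bis(benzyloxy)-2-(tert-butyldimethylsilyloxy)-5-methoxyphenyl]-2-[(4-methoxybenzyl)oxy]ethen-1-ol | COc1c(OCc2ccccc2)cc(O[Si](C)(C)C(C)(C)C)c(c1OCc1ccccc1)/C(O)=C/OCc1ccc(OC)cc1 | intermediate (not isolated)
15 | (2R,3S)-1-[4,6-bis(benzyloxy)-2-(tert-butyldimethylsilyloxy)-5-methoxyphenyl]-3-[4-(benzyloxy)phenyl]-3-hydroxy-2-[(4-methoxybenzyl)oxy]propan-1-one | COc1c(OCc2ccccc2)cc(O[Si](C)(C)C(C)(C)C)c(c1OCc1ccccc1)C(=O)[C@H](OCc1ccc(OC)cc1)[C@H](c1ccc(OCc2ccccc2)cc1)O | intermediate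
16 | (2R,3S)-1-[4,6-bis(benzyloxy)-2-hydroxy-5-methoxyphenyl]-3-[4-(benzyloxy)phenyl]-3-hydroxy-2-[(4-methoxybenzyl)oxy]propan-1-one | COc1c(OCc2ccccc2)cc(O)c(c1OCc1ccccc1)C(=O)[C@H](OCc1ccc(OC)cc1)[C@H](c1ccc(OCc2ccccc2)cc1)O | intermediate
17 | (2R,3R)-5,7-bis(benzyloxy)-2-[4-(benzyloxy)phenyl]-6-methoxy-3-[(4-methoxybenzyl)oxy]-2,3-dihydro-4H-chromen-4-one | COc1c(OCc3ccccc3)cc2c(c1OCc1ccccc1)C(=O)[C@H](OCc1ccc(OC)cc1)[C@@H](c1ccc(OCc3ccccc3)cc1)O2 | intermediate
18 | (2R,3R)-5,7-bis(benzyloxy)-2-[4-(benzyloxy)phenyl]-3-hydroxy-6-methoxy-2,3-dihydro-4H-chromen-4-one | COc1c(OCc3ccccc3)cc2c(c1OCc1ccccc1)C(=O)[C@H](O)[C@@H](c1ccc(OCc3ccccc3)cc1)O2 | intermediate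
19 | (2R,3R)-5,7-bis(benzyloxy)-2-[4-(benzyloxy)phenyl]-6-methoxy-4-oxo-3,4-dihydro-2H-chromen-3-yl acetate | COc1c(OCc3ccccc3)cc2c(c1OCc1ccccc1)C(=O)[C@H](OC(C)=O)[C@@H](c1ccc(OCc3ccccc3)cc1)O2 | intermediate
20 | (2R,3R)-5,7-dihydroxy-2-(4-hydroxyphenyl)-6-methoxy-4-oxo-3,4-dihydro-2H-chromen-3-yl acetate (6-methoxyaromadendrin 3-O-acetate) | COc1c(O)cc2c(c1O)C(=O)[C@H](OC(C)=O)[C@@H](c1ccc(O)cc1)O2 | target

## Step count and least certain steps

Total step count: 13 steps. Longest linear sequence: 13 steps (1 to 20); 12 and 13 are purchased and enter at step 8.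

Step 8 (key step).
- What may go wrong: premature tautomerisation of the enol to the plain O–H insertion ketone before it meets the electron-rich, weakly electrophilic aldehyde. Interception of the carbene by an ortho ether oxygen, followed by a 1,2-shift, is a second risk. Poor syn/anti or facial selectivity is possible for an enol derived from a ketone rather than an ester, and the adduct could suffer retro-aldol loss on handling.
- Fallback: it sets out from 8 and comes back at 18, replacing the carbene step by asymmetric epoxidation of a chalcone and ring closure by epoxide opening. Compound 8 is converted with MOMCl and i-Pr2NEt into the methoxymethyl ether 1-[4,6-bis(benzyloxy)-5-methoxy-2-(methoxymethoxy)phenyl]ethanone F1. Claisen–Schmidt condensation with 13 (KOH, EtOH) should give the chalcone (E)-1-[4,6-bis(benzyloxy)-5-methoxy-2-(methoxymethoxy)phenyl]-3-[4-(benzyloxy)phenyl]prop-2-en-1-one F2. Juliá–Colonna epoxidation (poly-L-leucine, urea–H2O2, 1,8-diazabicyclo[5.4.0]undec-7-ene, THF) is expected, by analogy with chalcone itself, to give the trans epoxide [(2R,3S)-3-[4-(benzyloxy)phenyl]oxiran-2-yl][4,6-bis(benzyloxy)-5-methoxy-2-(methoxymethoxy)phenyl]methanone F3. HCl in MeOH then removes the acetal, and the freed phenol opens the oxirane at the benzylic carbon with inversion, which leads to 18. Steps 12 and 13 follow unchanged.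

Step 10.
- What may go wrong: β-elimination of the activated benzylic oxygen across C2–C3, since C3–H is acidic, or ionisation at the 4-benzyloxybenzylic carbon, either of which erodes the clean inversion.
- Fallback: it sets out from 16 and comes back at 17 and makes no new compound (F0). The ring is closed by deliberate ionisation under Brønsted acid catalysis (camphorsulfonic acid, 4 Å MS, CH2Cl2, 0 °C). The benzylic cation is captured by the phenol, and the fixed C3 stereocentre should steer the aryl group into the equatorial, trans position. This stereoconvergent SN1 closure would also make the syn/anti ratio of step 8 less critical.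

Step 7.
- What may go wrong: migration or loss of the aryl silyl group at the lithium enolate stage (an O-to-O silyl shift), or incomplete C-acylation of the hindered enolate.
- Fallback: it sets out from 9 and comes back at 11 and avoids a lithium enolate. Soft enolisation (TMSOTf, Et3N, CH2Cl2, 0 °C) should give the silyl enol ether ({1-[4,6-bis(benzyloxy)-2-(tert-butyldimethylsilyloxy)-5-methoxyphenyl]ethenyl}oxy)trimethylsilane F4. N-Bromosuccinimide in THF at −78 °C converts it into the bromoketone 1-[4,6-bis(benzyloxy)-2-(tert-butyldimethylsilyloxy)-5-methoxyphenyl]-2-bromoethanone F5. N,N'-Ditosylhydrazine and 1,8-diazabicyclo[5.4.0]undec-7-ene in THF at 0 °C (N-alkylation followed by loss of two sulfinate groups) then give 11.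

Step 5.
- What may go wrong: acid-induced debenzylation of the very electron-rich ring, or O-imidate formation at the phenol in place of C-acylation.
- Fallback: it sets out from 6 and comes back at 8 and introduces the acyl carbon without strong acid. Magnesium-mediated ortho-formylation (MgCl2, Et3N, paraformaldehyde, MeCN, reflux) should give 4,6-bis(benzyloxy)-2-hydroxy-5-methoxybenzaldehyde F6. MeMgBr (excess, THF, 0 °C) gives racemic 3,5-bis(benzyloxy)-2-(1-hydroxyethyl)-4-methoxyphenol F7, and MnO2 in CH2Cl2 oxidises the benzylic alcohol to 8.

## Further compounds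

F1 | step 8 | 1-[4,6-bis(benzyloxy)-5-methoxy-2-(methoxymethoxy)phenyl]ethanone | COCOc1cc(OCc2ccccc2)c(OC)c(OCc2ccccc2)c1C(C)=O
F2 | step 8 | (E)-1-[4,6-bis(benzyloxy)-5-methoxy-2-(methoxymethoxy)phenyl]-3-[4-(benzyloxy)phenyl]prop-2-en-1-one | COCOc1cc(OCc2ccccc2)c(OC)c(OCc2ccccc2)c1C(=O)/C=C/c1ccc(OCc2ccccc2)cc1
F3 | step 8 | [(2R,3S)-3-[4-(benzyloxy)phenyl]oxiran-2-yl][4,6-bis(benzyloxy)-5-methoxy-2-(methoxymethoxy)phenyl]methanone | COCOc1cc(OCc2ccccc2)c(OC)c(OCc2ccccc2)c1C(=O)[C@@H]1O[C@H]1c1ccc(OCc2ccccc2)cc1
F0 | step 10 | none | none
F4 | step 7 | ({1-[4,6-bis(benzyloxy)-2-(tert-butyldimethylsilyloxy)-5-methoxyphenyl]ethenyl}oxy)trimethylsilane | C=C(O[Si](C)(C)C)c1c(O[Si](C)(C)C(C)(C)C)cc(OCc2ccccc2)c(OC)c1OCc1ccccc1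
F5 | step 7 | 1-[4,6-bis(benzyloxy)-2-(tert-butyldimethylsilyloxy)-5-methoxyphenyl]-2-bromoethanone | BrCC(=O)c1c(O[Si](C)(C)C(C)(C)C)cc(OCc2ccccc2)c(OC)c1OCc1ccccc1
F6 | step 5 | 4,6-bis(benzyloxy)-2-hydroxy-5-methoxybenzaldehyde | O=Cc1c(O)cc(OCc2ccccc2)c(OC)c1OCc1ccccc1
F7 | step 5 | 3,5-bis(benzyloxy)-2-(1-hydroxyethyl)-4-methoxyphenol (racemic) | CC(O)c1c(O)cc(OCc2ccccc2)c(OC)c1OCc1ccccc1
A1 | alternative 1 | 2-[3,5-bis(benzyloxy)-2-formyl-4-methoxyphenoxy]-2-[4-(benzyloxy)phenyl]acetaldehyde (racemic) | COc1c(OCc2ccccc2)cc(OC(C=O)c2ccc(OCc3ccccc3)cc2)c(C=O)c1OCc1ccccc1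
A2 | alternative 1 | (2R,3R)-5,7,4'-tri-O-benzyl-6-methoxyaromadendrin | COc1c(OCc3ccccc3)cc2c(c1OCc1ccccc1)C(=O)[C@H](O)[C@@H](c1ccc(OCc3ccccc3)cc1)O2
A3 | alternative 2 | 3,5-bis(benzyloxy)-2-(hydroxymethyl)-4-methoxyphenol | COc1c(OCc2ccccc2)cc(O)c(CO)c1OCc1ccccc1
A4 | alternative 2 | 3,5-bis(benzyloxy)-4-methoxy-6-methylidenecyclohexa-2,4-dien-1-one | C=C1C(=O)C=C(OCc2ccccc2)C(OC)=C1OCc1ccccc1
A5 | alternative 2 | (E)-2-[4-(benzyloxy)phenyl]ethenyl acetate | CC(=O)O/C=C/c1ccc(OCc2ccccc2)cc1
A6 | alternative 2 | (2R,3S)-5,7-bis(benzyloxy)-2-[4-(benzyloxy)phenyl]-6-methoxychroman-3-yl acetate | COc1c(OCc3ccccc3)cc2c(c1OCc1ccccc1)C[C@H](OC(C)=O)[C@@H](c1ccc(OCc3ccccc3)cc1)O2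
A7 | alternative 3 | 3,5-bis(benzyloxy)-4-methoxy-2-(trimethylsilyl)phenyl trifluoromethanesulfonate | COc1c(OCc2ccccc2)cc(OS(=O)(=O)C(F)(F)F)c([Si](C)(C)C)c1OCc1ccccc1
A8 | alternative 3 | 3,5-bis(benzyloxy)-1,2-didehydro-4-methoxybenzene | COC1=C(OCc2ccccc2)C#CC=C1OCc1ccccc1
A9 | alternative 3 | methyl (2R,3R)-3-[4-(benzyloxy)phenyl]-3-hydroxy-2-[(4-methoxybenzyl)oxy]propanoate | COC(=O)[C@H](OCc1ccc(OC)cc1)[C@@H](c1ccc(OCc2ccccc2)cc1)O
A10 | alternative 3 | (2R,3R)-5,7,4'-tri-O-benzyl-3-O-(4-methoxybenzyl)-6-methoxyaromadendrin | COc1c(OCc3ccccc3)cc2c(c1OCc1ccccc1)C(=O)[C@H](OCc1ccc(OC)cc1)[C@@H](c1ccc(OCc3ccccc3)cc1)O2
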